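In the eta run, the complex with one exchanged falls steadily through every reading, so I use that fall to decide whether elm can stay at its planned time or must be stopped earlier, while this complex can still be read.

in all of them: starting complex 0.20 M
- eta: incoming ligand 0.46 equiv; run made earlier
- delta: incoming ligand 0.86 equiv; run made earlier
- zeta: incoming ligand 1.1 equiv; run made earlier
- alder: incoming ligand 1.20 equiv; time 20 h
- elm: incoming ligand 0.500 equiv; time 20 h
- cedar: incoming ligand 1.50 equiv; time 20 h

- eta (time / h: complex with one exchanged / %, complex with two exchanged / %): 1.33: 30.4, 6.0; 4.00: 26.6, 3.1; 6.00: 18.2, 2.7; 10.0: 14.9, 2.2; 15.0: 11.1, 1.7
- delta (time / h: complex with one exchanged / %, complex with two exchanged / %): 3.00: 35.5, 13.4; 6.00: 27.7, 13.0; 8.00: 24.4, 10.1; 12.0: 19.2, 9.0; 15.0: 14.6, 6.8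
- zeta (time / h: complex with one exchanged / %, complex with two exchanged / %): 1.00: 38.0, 29.9; 2.00: 35.1, 25.2; 4.00: 31.0, 22.2; 8.00: 22.1, 14.5; 15.0: 12.4, 13.0

(standard deviation of a reading: 1 percentage point)

- which of these holds the largest part of the starting complex at the end of alder (starting complex / complex with one exchanged / complex with two exchanged)
- which of these holds the largest part of the starting complex at the end of elm (starting complex / complex with one exchanged / complex with two exchanged)
- which of these holds the largest part of the starting complex at the end of cedar (starting complex / complex with one exchanged / complex with two exchanged)
- how much complex with one exchanged is there at the end of elm, in percent of the starting complex charged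

At the first eta reading, the complex with one exchanged plus twice the complex with two exchanged comes to 42.4 % of the starting complex, against a charge of 0.46 equiv, and this sum leaves out the side product and the isomer of the product, which carry exchanged ligand too. I therefore treat the incoming ligand as the limiting reagent and reckon as if it takes no further part from that reading on. On that assumption the rate of the fall hangs on the concentration of the complex with one exchanged, and I reckon the fall as first order.

My carried quantity is the fall constant, the logarithm of the ratio of first to last reading divided by the time between them. Eta gives 0.0737 h⁻¹. Delta gives 0.0740 h⁻¹ and zeta 0.0800 h⁻¹, so the readings show nearly the same constant across these charges.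

I scale eta's last reading by the ratio of the charges and carry it on to 20 h with this constant, which gives 8.35 % for elm. Against a scatter of 1 percentage point, that is still readable, so I leave elm's time as it is.

The forecast, which says this complex “falls first-order in all three runs”, gives 7.7 % for elm, within 6.5 % to 9 %, a little below my figure. It names starting complex for alder, starting complex for elm and complex with two exchanged for cedar.

    complex with two exchanged ⇌ isomer of the product (K = 2.00, k = 0.151 h⁻¹)
    starting complex + incoming ligand → leaving ligand + complex with one exchanged (k = 43.9 L mol⁻¹ h⁻¹)
    complex with one exchanged → side product (k = 0.0767 h⁻¹)
    complex with one exchanged + incoming ligand → leaving ligand + complex with two exchanged (k = 32.5 L mol⁻¹ h⁻¹)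

Elm gives 7.39 %, which lies inside the forecast's range and 0.96 points below my figure. The largest holders are starting complex in alder, starting complex in elm and complex with two exchanged in cedar, as forecast. The neighbouring flask is elm read at 5.0 h, where incoming ligand stands at 0 % of its charge. Carrying elm's final value back over the 15.0 h between the two readings with the eta fall constant gives 22.3 %. That flask holds 23.4 % of the complex with one exchanged.

The numbers in the tables stem from a simulated flask from invented constants; scatter was added.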